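**Retrosynthetic overview**

- Asterelin A is a dibenzofuran-3-ol (ring A = C1–C4 with OH at C3, ring B = C6–C9) bridged from the bay carbon C1 through CH2CH2–p-phenylene (ring D)–O–catechol ring C–CH2CH2 back to C7. The last step is H2/Pd–C on a macrocyclic stilbene bis(benzyl ether), which saturates the C=C and removes both benzyl groups.
- The 18-membered ring is cut at the CH2–CH2 bond between dibenzofuran C7 and ring C. An intramolecular McMurry coupling of an open dialdehyde closes it as a stilbene, and this is the last ring formed.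
- Enabling feature: this bridge is a bibenzyl whose two carbons are both benzylic and, as ArCHO, of the same (acceptor) polarity. It lies on the unhindered C7 edge of ring B, far from the C1/C9 bay, and the rigid dibenzofuran, the p-phenylene ring D and the meta-linked ring C leave few rotors between the two formyl groups.
- The dialdehyde comes from a dibenzofuran aldehyde ester and a diaryl ether phosphonium salt (ring C–O–ring D, made by SNAr) through Wittig olefination at the bay carbon, diimide reduction, LiAlH4 and MnO2.
- The dibenzofuran comes from a Suzuki biaryl coupling (C9a–C9b bond), then BBr3 and an intramolecular SNAr closure of the furan ring. Ring order: rings A–D bought, furan ring in step 3, 18-membered ring in step 11.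

Key step: step 11

Assumption: the target carries no stereodescriptor and no stereocentre, so nothing has to be controlled; the alkene geometry of the two stilbene intermediates is left open because both C=C bonds are later saturated.

**Route**

Step 1
Reactants: 1 2-bromo-3,5-dimethoxybenzaldehyde; 2 [2-fluoro-4-(methoxycarbonyl)phenyl]boronic acid
Product: 3 methyl 3-fluoro-4-(2-formyl-4,6-dimethoxyphenyl)benzoate
Conditions: Pd(OAc)2 (cat.), SPhos (cat.), K3PO4, toluene/H2O, 80 °C
Reagents that add atoms: none
Why: Suzuki–Miyaura coupling: the SPhos-ligated palladium catalyst should insert into the di-ortho-substituted C–Br bond of 1 and couple the ortho-fluoro boronic acid faster than it protodeboronates, while C–F, CHO and CO2Me stay untouched, so the future C9a–C9b bond is set with the fluorine and the future furan oxygen on neighbouring ortho positions.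

Step 2
Reactants: 3 methyl 3-fluoro-4-(2-formyl-4,6-dimethoxyphenyl)benzoate
Product: 4 methyl 3-fluoro-4-(2-formyl-4,6-dihydroxyphenyl)benzoate
Conditions: BBr3, CH2Cl2, −78 to 0 °C; then H2O
Reagents that add atoms: none
Why: Lewis-acid O-demethylation with BBr3: the aryl methyl ethers should be cleaved at or below 0 °C faster than the methyl ester or the aldehyde is attacked, which frees both phenols of ring A.

Step 3
Reactants: 4 methyl 3-fluoro-4-(2-formyl-4,6-dihydroxyphenyl)benzoate
Product: 6 methyl 7-(benzyloxy)-9-formyldibenzo[b,d]furan-3-carboxylate, via hydroxydibenzofuran 5 (not isolated)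
Conditions: K2CO3, DMF, 120 °C; then BnBr, 25 °C
Reagents that add atoms: benzyl bromide, BrCc1ccccc1
Why: Intramolecular SNAr followed by Williamson etherification: only the phenoxide ortho to the biaryl bond can reach the C–F carbon (five-membered ring closure, fluoride inductively activated by the meta ester), so the furan ring should close regiospecifically, and the one phenoxide left over is then benzylated in the same flask.

Step 4
Reactants: 7 methyl 4-(benzyloxy)-3-hydroxybenzoate; 8 4-fluorobenzaldehyde
Product: 9 methyl 4-(benzyloxy)-3-(4-formylphenoxy)benzoate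
Conditions: K2CO3, DMF, 110 °C
Reagents that add atoms: none
Why: SNAr diaryl ether synthesis: the fluoride para to the formyl group of 8 should be displaced by the phenoxide of 7 through a Meisenheimer intermediate, the ester and the benzyl ether being inert to carbonate.

Step 5
Reactants: 9 methyl 4-(benzyloxy)-3-(4-formylphenoxy)benzoate
Product: 10 methyl 4-(benzyloxy)-3-[4-(hydroxymethyl)phenoxy]benzoate
Conditions: NaBH4, MeOH/THF, 0 °C
Reagents that add atoms: none
Why: Chemoselective borohydride reduction: the aldehyde should be reduced at 0 °C while the methyl benzoate is left alone.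

Step 6
Reactants: 10 methyl 4-(benzyloxy)-3-[4-(hydroxymethyl)phenoxy]benzoate
Product: 11 [4-[2-(benzyloxy)-5-(methoxycarbonyl)phenoxy]benzyl]triphenylphosphonium bromide
Conditions: PPh3·HBr, MeCN, reflux
Reagents that add atoms: triphenylphosphine hydrobromide, [Br-].c1ccc(cc1)[PH+](c1ccccc1)c1ccccc1
Why: Phosphonium salt formation from a benzylic alcohol: protonation by PPh3·HBr turns the hydroxyl of the p-aryloxybenzyl alcohol into a leaving group that triphenylphosphine displaces, so the bromide and phosphonium stages are merged.

Step 7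
Reactants: 6 methyl 7-(benzyloxy)-9-formyldibenzo[b,d]furan-3-carboxylate; 11 [4-[2-(benzyloxy)-5-(methoxycarbonyl)phenoxy]benzyl]triphenylphosphonium bromide
Product: 13 methyl 7-(benzyloxy)-9-[2-[4-[2-(benzyloxy)-5-(methoxycarbonyl)phenoxy]phenyl]ethenyl]dibenzo[b,d]furan-3-carboxylate (E/Z mixture), via ylide 12 (not isolated)
Conditions: K2CO3, 18-crown-6 (cat.), CH2Cl2, reflux
Reagents that add atoms: none
Why: Wittig olefination: solid–liquid phase-transfer deprotonation of 11 gives the semi-stabilised benzylic ylide 12, which should add to the non-enolisable bay aldehyde of 6 without touching the esters, and the E/Z ratio is irrelevant.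

Step 8
Reactants: 13 methyl 7-(benzyloxy)-9-[2-[4-[2-(benzyloxy)-5-(methoxycarbonyl)phenoxy]phenyl]ethenyl]dibenzo[b,d]furan-3-carboxylate
Product: 14 methyl 7-(benzyloxy)-9-[2-[4-[2-(benzyloxy)-5-(methoxycarbonyl)phenoxy]phenyl]ethyl]dibenzo[b,d]furan-3-carboxylate
Conditions: TsNHNH2 (excess), NaOAc, THF/H2O, reflux
Reagents that add atoms: none
Why: Diimide reduction: HN=NH generated in the flask from tosylhydrazide should deliver H2 in a concerted syn fashion to the stilbene C=C only, which keeps the two benzyl ethers that catalytic hydrogenation would cleave.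

Step 9
Reactants: 14 methyl 7-(benzyloxy)-9-[2-[4-[2-(benzyloxy)-5-(methoxycarbonyl)phenoxy]phenyl]ethyl]dibenzo[b,d]furan-3-carboxylate
Product: 15 [7-(benzyloxy)-9-[2-[4-[2-(benzyloxy)-5-(hydroxymethyl)phenoxy]phenyl]ethyl]dibenzo[b,d]furan-3-yl]methanol
Conditions: LiAlH4, THF, 0 °C
Reagents that add atoms: none
Why: Hydride reduction: LiAlH4 should take both aryl methyl esters to the benzylic alcohols, the ethers and the furan being inert.

Step 10
Reactants: 15 [7-(benzyloxy)-9-[2-[4-[2-(benzyloxy)-5-(hydroxymethyl)phenoxy]phenyl]ethyl]dibenzo[b,d]furan-3-yl]methanol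
Product: 16 7-(benzyloxy)-9-[2-[4-[2-(benzyloxy)-5-formylphenoxy]phenyl]ethyl]dibenzo[b,d]furan-3-carbaldehyde
Conditions: activated MnO2, CH2Cl2, 25 °C
Reagents that add atoms: none
Why: MnO2 oxidation: activated manganese dioxide should oxidise both benzylic alcohols to the aldehydes and stop there.

Step 11
Reactants: 16 7-(benzyloxy)-9-[2-[4-[2-(benzyloxy)-5-formylphenoxy]phenyl]ethyl]dibenzo[b,d]furan-3-carbaldehyde
Product: 18 bis-O-benzyl dehydroasterelin A (18-membered macrocyclic stilbene; C=C between dibenzofuran C7 and ring C; E/Z mixture), via titanium pinacolate 17 (not isolated)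
Conditions: TiCl4, Zn, pyridine, THF, reflux; 16 added by syringe pump (high dilution)
Reagents that add atoms: none
Why: Low-valent titanium transfers one electron to each formyl group; the two titanium-bound ketyl radicals, carbons of like polarity, couple to the pinacolate 17, which is deoxygenated on titanium to the stilbene 18 (intramolecular McMurry reaction). The closest known reaction type is the McMurry macrocyclisation of aromatic dialdehydes to stilbene-bridged cyclophanes and macrocyclic bis(bibenzyl) precursors. The one ring closed is the 18-membered ring, formed by joining the two chain termini (the C7 formyl group of the dibenzofuran and the formyl group on ring C) under pseudo-high dilution. The two carbinol stereocentres of 17 are transient and vanish on deoxygenation, the target has no stereocentre, and the E/Z geometry of 18 is erased in step 12. The selectivity needed is intra- over intermolecular coupling and alkene over arrested pinacol: slow addition keeps 16 dilute, both aldehydes are non-enolisable and unhindered, and the rigid dibenzofuran, the p-phenylene ring D and the meta-linked ring C leave only the CH2CH2 and ether hinges free, so the formyl groups can meet away from the crowded C1/C9 bay. Benzyl ethers, diaryl ethers and the furan should be inert to the reagent.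

Step 12
Reactants: 18 bis-O-benzyl dehydroasterelin A
Product: 19 asterelin A
Conditions: H2 (1 atm), 10% Pd/C, EtOAc/MeOH, 25 °C
Reagents that add atoms: none
Why: Heterogeneous catalytic hydrogenation and hydrogenolysis: Pd/C should saturate the stilbene and cleave both O-benzyl ethers in one operation, leaving the diaryl ether and the dibenzofuran intact, to deliver the target, which has no stereocentre.

**Compound list**

1 | 2-bromo-3,5-dimethoxybenzaldehyde | O=Cc1cc(OC)cc(OC)c1Br | starting material
2 | [2-fluoro-4-(methoxycarbonyl)phenyl]boronic acid | COC(=O)c1ccc(B(O)O)c(F)c1 | starting material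
3 | methyl 3-fluoro-4-(2-formyl-4,6-dimethoxyphenyl)benzoate | COC(=O)c1ccc(c(F)c1)-c1c(C=O)cc(OC)cc1OC | intermediate
4 | methyl 3-fluoro-4-(2-formyl-4,6-dihydroxyphenyl)benzoate | COC(=O)c1ccc(c(F)c1)-c1c(C=O)cc(O)cc1O | intermediate
5 | methyl 9-formyl-7-hydroxydibenzo[b,d]furan-3-carboxylate (not isolated) | COC(=O)c1ccc2c(c1)oc1cc(O)cc(C=O)c12 | intermediate
6 | methyl 7-(benzyloxy)-9-formyldibenzo[b,d]furan-3-carboxylate | COC(=O)c1ccc2c(c1)oc1cc(OCc3ccccc3)cc(C=O)c12 | intermediate
7 | methyl 4-(benzyloxy)-3-hydroxybenzoate | COC(=O)c1ccc(OCc2ccccc2)c(O)c1 | starting material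
8 | 4-fluorobenzaldehyde | O=Cc1ccc(F)cc1 | starting material
9 | methyl 4-(benzyloxy)-3-(4-formylphenoxy)benzoate | COC(=O)c1ccc(OCc2ccccc2)c(Oc2ccc(C=O)cc2)c1 | intermediate
10 | methyl 4-(benzyloxy)-3-[4-(hydroxymethyl)phenoxy]benzoate | COC(=O)c1ccc(OCc2ccccc2)c(Oc2ccc(CO)cc2)c1 | intermediate
11 | [4-[2-(benzyloxy)-5-(methoxycarbonyl)phenoxy]benzyl]triphenylphosphonium bromide | COC(=O)c1ccc(OCc2ccccc2)c(Oc2ccc(C[P+](c3ccccc3)(c3ccccc3)c3ccccc3)cc2)c1.[Br-] | intermediate
12 | methyl 4-(benzyloxy)-3-[4-[(triphenyl-λ5-phosphanylidene)methyl]phenoxy]benzoate, the ylide (not isolated) | COC(=O)c1ccc(OCc2ccccc2)c(Oc2ccc(C=P(c3ccccc3)(c3ccccc3)c3ccccc3)cc2)c1 | intermediate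
13 | methyl 7-(benzyloxy)-9-[2-[4-[2-(benzyloxy)-5-(methoxycarbonyl)phenoxy]phenyl]ethenyl]dibenzo[b,d]furan-3-carboxylate (E/Z mixture, geometry unspecified) | COC(=O)c1ccc2c(c1)oc1cc(OCc3ccccc3)cc(C=Cc3ccc(Oc4cc(ccc4OCc5ccccc5)C(=O)OC)cc3)c12 | intermediate
14 | methyl 7-(benzyloxy)-9-[2-[4-[2-(benzyloxy)-5-(methoxycarbonyl)phenoxy]phenyl]ethyl]dibenzo[b,d]furan-3-carboxylate | COC(=O)c1ccc2c(c1)oc1cc(OCc3ccccc3)cc(CCc3ccc(Oc4cc(ccc4OCc5ccccc5)C(=O)OC)cc3)c12 | intermediate
15 | [7-(benzyloxy)-9-[2-[4-[2-(benzyloxy)-5-(hydroxymethyl)phenoxy]phenyl]ethyl]dibenzo[b,d]furan-3-yl]methanol | OCc1ccc2c(c1)oc1cc(OCc3ccccc3)cc(CCc3ccc(Oc4cc(CO)ccc4OCc5ccccc5)cc3)c12 | intermediate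
16 | 7-(benzyloxy)-9-[2-[4-[2-(benzyloxy)-5-formylphenoxy]phenyl]ethyl]dibenzo[b,d]furan-3-carbaldehyde | O=Cc1ccc2c(c1)oc1cc(OCc3ccccc3)cc(CCc3ccc(Oc4cc(C=O)ccc4OCc5ccccc5)cc3)c12 | intermediate
17 | macrocyclic titanium pinacolate, drawn as the free 1,2-diol (diastereomer mixture, both carbinol centres transient, not isolated) | c1ccccc1COc1cc2c3c(c1)oc1cc(ccc13)C(O)C(O)c1ccc(OCc4ccccc4)c(c1)Oc1ccc(cc1)CC2 | intermediate
18 | bis-O-benzyl dehydroasterelin A, the 18-membered stilbene (E/Z mixture, geometry unspecified) | c1ccccc1COc1cc2c3c(c1)oc1cc(ccc13)C=Cc1ccc(OCc4ccccc4)c(c1)Oc1ccc(cc1)CC2 | intermediate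
19 | asterelin A | Oc1cc2c3c(c1)oc1cc(ccc13)CCc1ccc(O)c(c1)Oc1ccc(cc1)CC2 | target

**Step count and risks**

Total step count: 12. Longest linear sequence: 9 steps (steps 1–3 and 7–12 from 1; equally steps 4–12 from 7).

Three steps most likely to fail:

1. Step 11 (macrocyclisation). Intermolecular ketyl coupling may outrun ring closure and give oligomers, or the reaction may stop at the pinacol stage. The fallback is a ring contraction that sets out from 15 and returns at 18. Diol 15 would be converted with PBr3 (CH2Cl2, 0 °C) into the bis(bromomethyl) compound F1. Slow addition of F1 to Na2S·9H2O in EtOH/THF at high dilution should close the 19-membered cyclic sulfide F2 by two SN2 displacements. Oxidation (mCPBA, CH2Cl2, 0 °C) would give the cyclic sulfone F3. A Ramberg–Bäcklund reaction (KOH, CCl4, t-BuOH, 25–50 °C) should then extrude SO2 with contraction to the 18-membered stilbene 18, which continues with step 12.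

2. Step 3 (furan closure). Displacement of the fluoride, which is not resonance-activated, may be too slow, so that the aldehyde phenolate degrades at the temperature needed. The fallback is a metal-catalysed C–O coupling that sets out from 1 and returns at 5. Suzuki coupling of 1 with commercial [2-chloro-4-(methoxycarbonyl)phenyl]boronic acid (Pd(dppf)Cl2, K2CO3, dioxane/H2O, 80 °C, C–Cl bond untouched) would give the chloro biaryl F4. BBr3 would give the chloro diphenol F5. A palladium-catalysed intramolecular C–O coupling (Pd(OAc)2, tBuXPhos, K3PO4, toluene, 100 °C) should close the furan ring to 5, which is isolated here and benzylated as in step 3 to 6.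

3. Step 2 (demethylation). BBr3 may also cleave the methyl ester or attack the aldehyde before the hindered methyl ether next to the biaryl bond is removed. The fallback changes the order of events, sets out from 1 and returns at 4. Compound 1 is demethylated first (BBr3, CH2Cl2, −78 to 0 °C), when no ester is present, to 2-bromo-3,5-dihydroxybenzaldehyde F6. F6 is then coupled with 2 under the conditions of step 1, where the free phenols are carried as phenolates in the aqueous phosphate medium, to give 4.

**Further compounds**

F1 | step 11 | 7-(benzyloxy)-9-[2-[4-[2-(benzyloxy)-5-(bromomethyl)phenoxy]phenyl]ethyl]-3-(bromomethyl)dibenzo[b,d]furan | BrCc1ccc2c(c1)oc1cc(OCc3ccccc3)cc(CCc3ccc(Oc4cc(CBr)ccc4OCc5ccccc5)cc3)c12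
F2 | step 11 | 19-membered cyclic sulfide (CH2–S–CH2 in place of the bridge between dibenzofuran C7 and ring C; bis-O-benzyl) | c1ccccc1COc1cc2c3c(c1)oc1cc(ccc13)CSCc1ccc(OCc4ccccc4)c(c1)Oc1ccc(cc1)CC2
F3 | step 11 | 19-membered cyclic sulfone (CH2–SO2–CH2 in place of the bridge between dibenzofuran C7 and ring C; bis-O-benzyl) | c1ccccc1COc1cc2c3c(c1)oc1cc(ccc13)CS(=O)(=O)Cc1ccc(OCc4ccccc4)c(c1)Oc1ccc(cc1)CC2
F4 | step 3 | methyl 3-chloro-4-(2-formyl-4,6-dimethoxyphenyl)benzoate | COC(=O)c1ccc(c(Cl)c1)-c1c(C=O)cc(OC)cc1OC
F5 | step 3 | methyl 3-chloro-4-(2-formyl-4,6-dihydroxyphenyl)benzoate | COC(=O)c1ccc(c(Cl)c1)-c1c(C=O)cc(O)cc1O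
F6 | step 2 | 2-bromo-3,5-dihydroxybenzaldehyde | O=Cc1cc(O)cc(O)c1Br
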